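**Plan**

- Retrosynthesis: the four benzyl ethers come off last. Ring A is cut at C4a–C5 (Claisen condensation) and at C8–C8a (vinylogous Mukaiyama–Michael addition, then dehydrosilylation). Ring C is cut at C2–C3 and O1–C8a (hetero-Diels–Alder). The biaryl bond is cut by Suzuki coupling, and the flavone goes back to a chalcone.
- Enabling feature: ring C of the flavanone (O1, C2, C3, C4, C4a, C8a) is a 2-aryl-2,3-dihydropyran-4-one. Its C2–C3 and O1–C8a bonds map onto an aryl aldehyde C=O and 1-methoxy-3-silyloxybutadiene, and the enol ether bond C4a=C8a kept by the adduct is where ring A is fused afterwards.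
- Forward order: flavone unit (chalcone, oxidative cyclisation), biaryl bond, ring C of the flavanone (step 7), ring A of the flavanone (steps 8 and 9), debenzylation.
- Stereochemistry: the only stereocentre, C2 (S), is set in step 7 by the (S)-BINOL–titanium catalyst. Later steps avoid conditions that open ring C.

Key step: step 7

Ar in the names below = 4-(benzyloxy)-3-{2-(benzyloxy)-5-[5,7-bis(benzyloxy)-4-oxo-4H-chromen-2-yl]phenyl}phenyl.

Assumption: (S)-BINOL with Ti(OiPr)4 is taken to deliver the diene to the Si face of an aromatic aldehyde, the sense of the related BINOL–titanium allylation; if a model aldehyde shows the opposite sense, (R)-BINOL is used and nothing else changes.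

**Route**

Step 1
Reactants: 1 3-bromo-4-hydroxybenzaldehyde
Product: 2 4-(benzyloxy)-3-bromobenzaldehyde
Conditions: BnBr, K2CO3, DMF, 25 °C
Reagents that add atoms: benzyl bromide, BrCc1ccccc1
Why: Williamson etherification of an acidic para-formyl phenol, with a non-enolisable aldehyde that is inert to carbonate.

Step 2
Reactants: 3 2',4',6'-trihydroxyacetophenone
Product: 4 1-[2,4-bis(benzyloxy)-6-hydroxyphenyl]ethanone
Conditions: BnBr (2.1 equiv), K2CO3, DMF, 25 °C
Reagents that add atoms: benzyl bromide, BrCc1ccccc1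
Why: Williamson etherification in which the hydroxyl hydrogen-bonded to the acetyl group is the least nucleophilic and should stay free, as the later pyranone closure requires.

Step 3
Reactants: 4 1-[2,4-bis(benzyloxy)-6-hydroxyphenyl]ethanone; 2 4-(benzyloxy)-3-bromobenzaldehyde
Product: 5 (E)-1-[2,4-bis(benzyloxy)-6-hydroxyphenyl]-3-[4-(benzyloxy)-3-bromophenyl]prop-2-en-1-one
Conditions: KOH, EtOH/THF, 25 °C; then dilute HCl
Reagents that add atoms: none
Why: Claisen–Schmidt condensation of a methyl ketone with a non-enolisable aldehyde, the E enone arising by E1cB dehydration.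

Step 4
Reactants: 5 (E)-1-[2,4-bis(benzyloxy)-6-hydroxyphenyl]-3-[4-(benzyloxy)-3-bromophenyl]prop-2-en-1-one
Product: 6 5,7-bis(benzyloxy)-2-[4-(benzyloxy)-3-bromophenyl]-4H-chromen-4-one
Conditions: I2 (10 mol%), DMSO, 120 °C
Reagents that add atoms: none
Why: Oxidative cyclisation of a 2'-hydroxychalcone (oxa-Michael closure, then iodine/DMSO dehydrogenation), a standard flavone synthesis that leaves the aryl bromide and benzyl ethers alone.

Step 5
Reactants: 2 4-(benzyloxy)-3-bromobenzaldehyde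
Product: 7 4-(benzyloxy)-3-(4,4,5,5-tetramethyl-1,3,2-dioxaborolan-2-yl)benzaldehyde
Conditions: B2pin2, PdCl2(dppf) (3 mol%), KOAc, 1,4-dioxane, 90 °C
Reagents that add atoms: bis(pinacolato)diboron, CC1(C)OB(OC1(C)C)B1OC(C)(C)C(C)(C)O1
Why: Miyaura borylation of an aryl bromide, in which the weak acetate base prevents onward coupling and the aldehyde is tolerated.

Step 6
Reactants: 6 5,7-bis(benzyloxy)-2-[4-(benzyloxy)-3-bromophenyl]-4H-chromen-4-one; 7 4-(benzyloxy)-3-(4,4,5,5-tetramethyl-1,3,2-dioxaborolan-2-yl)benzaldehyde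
Product: 8 4-(benzyloxy)-3-{2-(benzyloxy)-5-[5,7-bis(benzyloxy)-4-oxo-4H-chromen-2-yl]phenyl}benzaldehyde (ArCHO)
Conditions: Pd(OAc)2 (5 mol%), SPhos (10 mol%), K3PO4, toluene/H2O, 90 °C
Reagents that add atoms: none
Why: Suzuki–Miyaura coupling giving a biaryl with only two ortho substituents, which a dialkylbiarylphosphine catalyst handles and which has no configurationally stable axis.

Step 7
Reactants: 8 ArCHO; 9 (E)-1-methoxy-3-(trimethylsilyloxy)buta-1,3-diene
Product: 11 (2S)-2-Ar-2,3-dihydro-4H-pyran-4-one, via silylated aldol adduct 10 (not isolated)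
Conditions: (S)-BINOL (20 mol%), Ti(OiPr)4 (10 mol%), CF3CO2H (cat.), 4 Å MS, Et2O/CH2Cl2, −20 °C; then CF3CO2H, CH2Cl2, 0 °C
Reagents that add atoms: none
Why: The chiral BINOL–titanium Lewis acid binds the aldehyde oxygen and the CH2 terminus of the diene adds to the carbonyl carbon (Mukaiyama aldol pathway, C2–C3 bond) to give silyl ether 10, after which trifluoroacetic acid closes O1 onto the methoxy-bearing carbon and expels methanol. This is the known BINOL–titanium catalysed hetero-Diels–Alder reaction of aromatic aldehydes with 1-methoxy-3-silyloxybutadiene, which gives 2-aryl-2,3-dihydropyran-4-ones. Ring C closes in a formal [4+2] sense, the O1–C8a bond arising by 6-endo-trig oxa-Michael addition followed by β-elimination. The C2 centre is set by the catalyst alone: the (S)-BINOL complex is expected to expose the Si face of the formyl group, which gives the (S) configuration. The step needs chemoselectivity for the aldehyde and a catalysed pathway that outruns the background reaction; the aldehyde is aromatic, free of ortho substituents and the only carbonyl able to act as a heterodienophile, because the flavone carbonyl is a vinylogous ester, while sieves and low temperature hold back the uncatalysed addition.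

Step 8
Reactants: 11 (2S)-2-Ar-2,3-dihydro-4H-pyran-4-one; 12 1-methoxy-1,3-bis(trimethylsilyloxy)buta-1,3-diene
Product: 14 methyl 4-[(2S)-2-Ar-4-oxo-3,4-dihydro-2H-pyran-6-yl]-3-oxobutanoate, via bis(silyl) Michael adduct 13 (not isolated)
Conditions: TMSOTf (10 mol%), CH2Cl2, −78 °C; Et3N, concentrate; then Pd(OAc)2 (10 mol%), O2 (1 atm), DMSO, 25 °C; aq. NH4Cl
Reagents that add atoms: none
Why: Catalytic silyl triflate turns the vinylogous ester into a 4-silyloxy oxocarbenium ion that the terminal carbon of the bis(silyl) dienol ether attacks at C8a (vinylogous Mukaiyama–Michael addition, expected trans to Ar), and the ring silyl enol ether is then dehydrosilylated regiospecifically by palladium diacetate under oxygen (Saegusa–Ito oxidation), which restores C4a=C8a, erases the temporary C8a centre and leaves C2 untouched.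

Step 9
Reactants: 14 methyl 4-[(2S)-2-Ar-4-oxo-3,4-dihydro-2H-pyran-6-yl]-3-oxobutanoate
Product: 15 (2S)-2-Ar-5,7-dihydroxy-2,3-dihydro-4H-chromen-4-one
Conditions: DBU (2.5 equiv), toluene, 0 → 40 °C; then AcOH
Reagents that add atoms: none
Why: Intramolecular Claisen condensation of the polyketide type, in which the dienolate formed at the doubly activated C8 methylene acylates the ester carbon through C4a in a six-membered transition state (the aldol mode would need a bridgehead alkene), methanol is lost and the dione tautomerises irreversibly to the phloroglucinol ring, while the amidine base in a non-polar solvent is too weak to enolise C3 and open ring C, so C2 should keep its configuration.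

Step 10
Reactants: 15 (2S)-2-Ar-5,7-dihydroxy-2,3-dihydro-4H-chromen-4-one
Product: 16 (2S)-5,7-dihydroxy-2-{4-hydroxy-3-[2-hydroxy-5-(5,7-dihydroxy-4-oxo-4H-chromen-2-yl)phenyl]phenyl}-2,3-dihydro-4H-chromen-4-one
Conditions: H2 (1 atm), 10% Pd/C, THF/MeOH, 25 °C
Reagents that add atoms: none
Why: Hydrogenolysis of four benzyl aryl ethers under neutral conditions, stopped after four equivalents of hydrogen so that the flavone C2=C3 bond, the ketones and the benzylic C2–O1 bond are kept and C2 is not epimerised.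

**Compound list**

1 | 3-bromo-4-hydroxybenzaldehyde | O=Cc1ccc(O)c(Br)c1 | starting material
2 | 4-(benzyloxy)-3-bromobenzaldehyde | O=Cc1ccc(OCc2ccccc2)c(Br)c1 | intermediate
3 | 2',4',6'-trihydroxyacetophenone | CC(=O)c1c(O)cc(O)cc1O | starting material
4 | 1-[2,4-bis(benzyloxy)-6-hydroxyphenyl]ethanone | CC(=O)c1c(O)cc(OCc2ccccc2)cc1OCc1ccccc1 | intermediate
5 | (E)-1-[2,4-bis(benzyloxy)-6-hydroxyphenyl]-3-[4-(benzyloxy)-3-bromophenyl]prop-2-en-1-one | O=C(/C=C/c1ccc(OCc2ccccc2)c(Br)c1)c1c(O)cc(OCc2ccccc2)cc1OCc1ccccc1 | intermediate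
6 | 5,7-bis(benzyloxy)-2-[4-(benzyloxy)-3-bromophenyl]-4H-chromen-4-one | O=c1cc(-c2ccc(OCc3ccccc3)c(Br)c2)oc2cc(OCc3ccccc3)cc(OCc3ccccc3)c12 | intermediate
7 | 4-(benzyloxy)-3-(4,4,5,5-tetramethyl-1,3,2-dioxaborolan-2-yl)benzaldehyde | O=Cc1ccc(OCc2ccccc2)c(B2OC(C)(C)C(C)(C)O2)c1 | intermediate
8 | 4-(benzyloxy)-3-{2-(benzyloxy)-5-[5,7-bis(benzyloxy)-4-oxo-4H-chromen-2-yl]phenyl}benzaldehyde (ArCHO) | O=Cc1ccc(OCc2ccccc2)c(-c2cc(-c3cc(=O)c4c(OCc5ccccc5)cc(OCc5ccccc5)cc4o3)ccc2OCc2ccccc2)c1 | intermediate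
9 | (E)-1-methoxy-3-(trimethylsilyloxy)buta-1,3-diene | CO/C=C/C(=C)O[Si](C)(C)C | starting material
10 | (5S,1E)-5-Ar-1-methoxy-5-(trimethylsilyloxy)pent-1-en-3-one | CO/C=C/C(=O)C[C@@H](c1ccc(OCc2ccccc2)c(-c2cc(-c3cc(=O)c4c(OCc5ccccc5)cc(OCc5ccccc5)cc4o3)ccc2OCc2ccccc2)c1)O[Si](C)(C)C | intermediate
11 | (2S)-2-Ar-2,3-dihydro-4H-pyran-4-one | O=C1C[C@@H](c2ccc(OCc3ccccc3)c(-c3cc(-c4cc(=O)c5c(OCc6ccccc6)cc(OCc6ccccc6)cc5o4)ccc3OCc3ccccc3)c2)OC=C1 | intermediate
12 | 1-methoxy-1,3-bis(trimethylsilyloxy)buta-1,3-diene (bis(silyl) dienol ether of methyl acetoacetate; ketene acetal geometry immaterial) | C=C(O[Si](C)(C)C)C=C(OC)O[Si](C)(C)C | starting material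
13 | methyl 4-[(2R,6S)-6-Ar-4-(trimethylsilyloxy)-5,6-dihydro-2H-pyran-2-yl]-3-(trimethylsilyloxy)but-2-enoate (side-chain enol ether geometry undefined) | C[Si](C)(C)OC1=C[C@@H](CC(O[Si](C)(C)C)=CC(=O)OC)O[C@H](c2ccc(OCc3ccccc3)c(-c3cc(-c4cc(=O)c5c(OCc6ccccc6)cc(OCc6ccccc6)cc5o4)ccc3OCc3ccccc3)c2)C1 | intermediate
14 | methyl 4-[(2S)-2-Ar-4-oxo-3,4-dihydro-2H-pyran-6-yl]-3-oxobutanoate | O=C1C[C@@H](c2ccc(OCc3ccccc3)c(-c3cc(-c4cc(=O)c5c(OCc6ccccc6)cc(OCc6ccccc6)cc5o4)ccc3OCc3ccccc3)c2)OC(CC(=O)CC(=O)OC)=C1 | intermediate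
15 | (2S)-2-Ar-5,7-dihydroxy-2,3-dihydro-4H-chromen-4-one | O=C1C[C@@H](c2ccc(OCc3ccccc3)c(-c3cc(-c4cc(=O)c5c(OCc6ccccc6)cc(OCc6ccccc6)cc5o4)ccc3OCc3ccccc3)c2)Oc2cc(O)cc(O)c21 | intermediate
16 | (2S)-5,7-dihydroxy-2-{4-hydroxy-3-[2-hydroxy-5-(5,7-dihydroxy-4-oxo-4H-chromen-2-yl)phenyl]phenyl}-2,3-dihydro-4H-chromen-4-one | O=C1C[C@@H](c2ccc(O)c(-c3cc(-c4cc(=O)c5c(O)cc(O)cc5o4)ccc3O)c2)Oc2cc(O)cc(O)c21 | target

**Count and risks**

Total steps: 10. Longest linear sequence: 8 steps (1, 3, 4, 6, 7, 8, 9, 10).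

Step 9 is the most exposed. The dienolate may acylate the enolisable β-keto ester too slowly, and longer or stronger base treatment would let ring C open by retro-oxa-Michael elimination and reclose without facial control, eroding the configuration at C2. The fallback closes ring A without base through an acylketene. It sets out from 11 and runs the addition and dehydrosilylation of step 8 with 2,2-dimethyl-6-methylidene-4-(trimethylsilyloxy)-4H-1,3-dioxine F1 in place of 12. F1 is made from commercial 2,2,6-trimethyl-4H-1,3-dioxin-4-one with LiN(iPr)2 and Me3SiCl. The sequence passes through ring silyl enol ether F2 (not isolated) and gives dioxinone enone F3. Heating F3 in dilute toluene at 110 °C expels acetone and leaves acylketene F4. The enol of F4 is a dienylketene, which should form the C4a–C5 bond by 6π-electrocyclisation (or direct C-acylation at C4a) and tautomerise to 15, where the route is rejoined.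

Step 8 comes second. The palladium dehydrosilylation may stall: the silyl enol ethers can be protodesilylated before oxidation, or the β-keto ester can tie up palladium, leaving the saturated tetrahydropyranone. The silyl triflate may also ionise the benzylic C2–O1 bond if the temperature rises. The fallback replaces oxidation by addition–elimination on a halo-enone. From 11, pyridinium tribromide in pyridine/CH2Cl2 at 0 °C gives bromo enone F5. The same silyl-triflate-catalysed addition of 12 gives bis(silyl) bromo adduct F6 (not isolated), and mild acid hydrolysis gives bromo ketone F7. Et3N or DBU then removes HBr across C4a–C8a and delivers 14.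

Step 7 is third. Enantioface selection may be poor, because the flavone carbonyl and four benzyloxy groups can bind titanium and the sparingly soluble aldehyde may react through an uncatalysed pathway at the temperature needed to dissolve it. The fallback sets C2 by reagent control. From 8, asymmetric allylboration with the B-allyldiisopinocampheylborane antipode that attacks the Si face gives homoallylic alcohol F8. Wacker oxidation (PdCl2, CuCl, O2, DMF/H2O) gives β-hydroxy ketone F9. Condensation with N,N-dimethylformamide dimethyl acetal gives enaminone F10, which CF3CO2H closes to 11.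

Further compounds

F1 | step 9 | 2,2-dimethyl-6-methylidene-4-(trimethylsilyloxy)-4H-1,3-dioxine | C=C1C=C(O[Si](C)(C)C)OC(C)(C)O1
F2 | step 9 | 6-{[(2R,6S)-6-Ar-4-(trimethylsilyloxy)-5,6-dihydro-2H-pyran-2-yl]methyl}-2,2-dimethyl-4H-1,3-dioxin-4-one | C[Si](C)(C)OC1=C[C@@H](CC2=CC(=O)OC(C)(C)O2)O[C@H](c2ccc(OCc3ccccc3)c(-c3cc(-c4cc(=O)c5c(OCc6ccccc6)cc(OCc6ccccc6)cc5o4)ccc3OCc3ccccc3)c2)C1
F3 | step 9 | (2S)-2-Ar-6-[(2,2-dimethyl-4-oxo-4H-1,3-dioxin-6-yl)methyl]-2,3-dihydro-4H-pyran-4-one | O=C1C[C@@H](c2ccc(OCc3ccccc3)c(-c3cc(-c4cc(=O)c5c(OCc6ccccc6)cc(OCc6ccccc6)cc5o4)ccc3OCc3ccccc3)c2)OC(CC2=CC(=O)OC(C)(C)O2)=C1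
F4 | step 9 | 4-[(2S)-2-Ar-4-oxo-3,4-dihydro-2H-pyran-6-yl]-3-oxobut-1-en-1-one (acylketene) | O=C=CC(=O)CC1=CC(=O)C[C@@H](c2ccc(OCc3ccccc3)c(-c3cc(-c4cc(=O)c5c(OCc6ccccc6)cc(OCc6ccccc6)cc5o4)ccc3OCc3ccccc3)c2)O1
F5 | step 8 | (2S)-2-Ar-5-bromo-2,3-dihydro-4H-pyran-4-one | O=C1C[C@@H](c2ccc(OCc3ccccc3)c(-c3cc(-c4cc(=O)c5c(OCc6ccccc6)cc(OCc6ccccc6)cc5o4)ccc3OCc3ccccc3)c2)OC=C1Br
F6 | step 8 | methyl 4-[(2R,6S)-6-Ar-3-bromo-4-(trimethylsilyloxy)-5,6-dihydro-2H-pyran-2-yl]-3-(trimethylsilyloxy)but-2-enoate | C[Si](C)(C)OC1=C(Br)[C@@H](CC(O[Si](C)(C)C)=CC(=O)OC)O[C@H](c2ccc(OCc3ccccc3)c(-c3cc(-c4cc(=O)c5c(OCc6ccccc6)cc(OCc6ccccc6)cc5o4)ccc3OCc3ccccc3)c2)C1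
F7 | step 8 | methyl 4-[(2R,6S)-6-Ar-3-bromo-4-oxotetrahydro-2H-pyran-2-yl]-3-oxobutanoate (both bromide epimers) | O=C1C[C@@H](c2ccc(OCc3ccccc3)c(-c3cc(-c4cc(=O)c5c(OCc6ccccc6)cc(OCc6ccccc6)cc5o4)ccc3OCc3ccccc3)c2)O[C@H](CC(=O)CC(=O)OC)C1Br
F8 | step 7 | (1S)-1-Ar-but-3-en-1-ol | C=CC[C@@H](c1ccc(OCc2ccccc2)c(-c2cc(-c3cc(=O)c4c(OCc5ccccc5)cc(OCc5ccccc5)cc4o3)ccc2OCc2ccccc2)c1)O
F9 | step 7 | (4S)-4-Ar-4-hydroxybutan-2-one | CC(=O)C[C@@H](c1ccc(OCc2ccccc2)c(-c2cc(-c3cc(=O)c4c(OCc5ccccc5)cc(OCc5ccccc5)cc4o3)ccc2OCc2ccccc2)c1)O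
F10 | step 7 | (5S,1E)-5-Ar-1-(dimethylamino)-5-hydroxypent-1-en-3-one | CN(C)/C=C/C(=O)C[C@@H](c1ccc(OCc2ccccc2)c(-c2cc(-c3cc(=O)c4c(OCc5ccccc5)cc(OCc5ccccc5)cc4o3)ccc2OCc2ccccc2)c1)O
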